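In a one-step world the open intermediate would be captured at one constant rate, so I reckoned that world first and treated the slowing as a correction to it.

| setting | cedar | green | blue |
|---|---|---|---|
| starting material | 0.019 M | 0.013 M | 0.013 M |
| partner | 0.0117 M | 0.0120 M | 0.0350 M |
| remark | run made earlier |  |  |
| time |  | 20 min | 20 min |

cedar run (percent of the starting material charged)

| time / min | isomer of the product / % | target / % | open intermediate / % | starting material / % |
|---|---|---|---|---|
| 0.833 | 0 | 1.2 | 13.9 | 84.7 |
| 2.50 | 0.1 | 3.7 | 37.6 | 58.6 |
| 5.00 | 2.2 | 8.0 | 55.8 | 35.7 |
| 8.00 | 4.9 | 13.8 | 63.4 | 16.0 |

(scatter of a reading: 1 percentage point)

* which of these there is most of at the end, counted by the starting material in it, green (target / isomer of the product / open intermediate / starting material)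
* which of these there is most of at the end, counted by the starting material in it, blue (target / isomer of the product / open intermediate / starting material)
* the largest of these amounts at the end, in percent of the starting material charged, green
* the largest of these amounts at the end, in percent of the starting material charged, blue

- the numbers in the tables scatter with a standard deviation of 1 percentage point

By 8.00 min the cedar run had lost 0.0160 M of starting material against 0.0117 M of partner charged, so I took the opening to need no partner. The reading at 5.00 min gave an opening constant k_A of 0.206 min⁻¹. The growth of target plus isomer from 5.00 min to 8.00 min, divided by the mean open intermediate and the mean partner left, gave a capture constant k_c of 5.31 M⁻¹ min⁻¹.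

The starting capture rate w, a pseudo-first-order constant equal to k_c times the partner charge, was 0.0637 min⁻¹ in green and 0.186 min⁻¹ in blue. I counted two things that slow it. The open intermediate arrives late by the inverse of k_A, 4.85 min, which leaves a capture time T of 15.1 min, a factor of 0.755. I also assumed that each capture spends one partner. A first pass at constant w put the unspent fraction of the charge at the end at 0.329 in green and 0.651 in blue, and averaging that with the start gave mean factors of 0.665 and 0.825. The capture exponent L, the product of w, T and the mean factor, came to 0.641 in green and 2.32 in blue. I took exp(−L) as the open intermediate left, 52.7% in green and 9.80% in blue.

The forecast named open intermediate at 50% for green and isomer of the product at 54% for blue, adding that “this depends on the poorly defined isomerisation rate”.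

Green gave open intermediate at 53.1%; blue gave target at 44.5%, with isomer at 38.8% and open intermediate at 15.2%.

    partner → second intermediate (k = 0.0390 s⁻¹)
    target ⇌ isomer of the product (K = 1.30, k = 0.00188 s⁻¹)
    starting material → open intermediate (k = 0.00346 s⁻¹)
    open intermediate + second intermediate → target (k = 0.0812 M⁻¹ s⁻¹)

Against the open intermediate of 53.1% in green and 15.2% in blue stood my exp(−L) values of 52.7% and 9.80%. The forecast and blue part on the isomer of the product: in green the step between target and isomer of the product, taken alone and both ways together, has a relaxation half-life of 3.47 min, shorter than 20 min. In blue, isomer of the product over target stood at 0.870, below the equilibrium constant of 1.3. Take green with 0.033 M of starting material: the first pass asks 0.0204 M of partner against 0.0120 M, so in this reckoning I set the end factor to zero, which makes L 0.482 and exp(−L) 61.7%. The computed flask holds 67.6% open intermediate.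

The readings are simulated on assumed constants, and the scatter is random.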